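**Strategy.** The plan cuts the chain on both sides of C5 (bonds C4–C5 and C5–C6; C1 is the benzylic carbon). C5, the carbinol carbon lying between the C4 methylene and the pentyl chain, is treated as a twofold nucleophilic carbonyl equivalent, and O3–C3–C4 as the imprint of a terminal epoxide. The dimethoxybenzene ring is a spectator and no ring is formed. One flask joins a 2-silyl-1,3-dithiane, the (S)-epoxide carrying the arylethyl chain and 1-iodopentane through a solvent-triggered silyl shift from carbon to oxygen, giving C1–C10 with O3 silylated and C5 masked as a dithiane. Unmasking and a hydroxyl-directed Tishchenko reduction then set C5 and place the acetate on O3.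

Key step: step 4

Remark: the chain is numbered from the benzylic carbon C1 to the methyl carbon C10. The target is (3S,5S), which is the 3,5-anti arrangement. (S)-Epichlorohydrin maps onto the (S)-epoxide and onto C3 = S without any inversion.

**Step 1**
Reactants: 1 3,4-dimethoxybenzyl chloride; 2 (S)-epichlorohydrin
Product: 4 (2S)-1-chloro-4-(3,4-dimethoxyphenyl)butan-2-ol, via 3,4-dimethoxybenzylmagnesium chloride 3 (not isolated)
Conditions: Mg turnings, THF, 0 °C (slow addition of 1); then 2, CuI (10 mol%), THF, −40 → −20 °C; aq. NH4Cl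
Reagents that add atoms: none
Why: Magnesium inserts into the benzylic C–Cl bond to give 3, and copper-catalysed Grignard opening of the epoxide at its unsubstituted carbon is faster at low temperature than displacement of chloride, so the stereocentre of 2 is not touched and keeps the S descriptor.

**Step 2**
Reactants: 4 (2S)-1-chloro-4-(3,4-dimethoxyphenyl)butan-2-ol
Product: 5 (2S)-2-[2-(3,4-dimethoxyphenyl)ethyl]oxirane
Conditions: NaOH (2 M aq.), THF, 0 °C → rt
Reagents that add atoms: none
Why: Intramolecular Williamson etherification (chlorohydrin-to-epoxide closure) displaces chloride at the primary carbon only, so the carbinol carbon is not involved and stays S.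

**Step 3**
Reactants: 6 1,3-dithiane
Product: 8 2-(tert-butyldimethylsilyl)-1,3-dithiane, via 2-lithio-1,3-dithiane 7 (not isolated)
Conditions: n-BuLi, THF, −30 °C; TBSCl, −78 °C → rt
Reagents that add atoms: tert-butyldimethylsilyl chloride (TBSCl), CC(C)(C)[Si](C)(C)Cl
Why: Corey–Seebach deprotonation of the C2–H flanked by two sulfur atoms gives 7, which is silylated at carbon by substitution at silicon; no stereocentre is involved.

**Step 4**
Reactants: 8 2-(tert-butyldimethylsilyl)-1,3-dithiane; 5 (2S)-2-[2-(3,4-dimethoxyphenyl)ethyl]oxirane; 9 1-iodopentane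
Product: 13 tert-butyl{[(2S)-4-(3,4-dimethoxyphenyl)-1-(2-pentyl-1,3-dithian-2-yl)butan-2-yl]oxy}dimethylsilane, via 2-lithio-2-(tert-butyldimethylsilyl)-1,3-dithiane 10 (not isolated), via lithium alkoxide adduct 11 (not isolated), via Brook-rearranged 2-lithiodithiane 12 (not isolated)
Conditions: t-BuLi, Et2O, −78 → −45 °C; 5, Et2O, −78 → −25 °C; then 9, HMPA, THF, −78 °C → rt
Reagents that add atoms: none
Why: tert-Butyllithium removes the C2–H of 8 to give 10, which in ether opens epoxide 5 by SN2 attack at the unsubstituted ring carbon (bond C4–C5) to give alkoxide 11; 11 persists in ether, but HMPA loosens the O–Li ion pair so that silicon moves from carbon to oxygen through a five-membered silicate (1,4-Brook rearrangement), and the sulfur-stabilised carbanion 12 released in this way is alkylated by primary iodide 9 (bond C5–C6). The closest known reaction type is the multicomponent linchpin coupling of 2-silyl-1,3-dithianes with an epoxide and a second electrophile, an anion relay built on Corey–Seebach umpolung. No ring is closed and no stereocentre is created, because the stereogenic epoxide carbon is not attacked and C3 therefore stays S. Three selectivities are needed: opening at the CH2 terminus, which the monosubstituted epoxide secures on steric grounds; a strict order of the two electrophiles, which is secured by withholding HMPA until 5 is consumed, since only the silyl shift can generate the second anion; and substitution in preference to elimination in the last stage, which the unhindered primary iodide secures. Keeping tert-butyllithium slightly below the amount of 8 ensures that no free alkyllithium meets 5 or 9.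

**Step 5**
Reactants: 13 tert-butyl{[(2S)-4-(3,4-dimethoxyphenyl)-1-(2-pentyl-1,3-dithian-2-yl)butan-2-yl]oxy}dimethylsilane
Product: 14 (2S)-4-(3,4-dimethoxyphenyl)-1-(2-pentyl-1,3-dithian-2-yl)butan-2-ol
Conditions: TBAF, THF, 0 °C → rt
Reagents that add atoms: none
Why: Fluoride-induced cleavage of the Si–O bond (TBAF desilylation) is driven by the strong Si–F bond and leaves the dithioketal, the aryl ethers and the C3 stereocentre untouched.

**Step 6**
Reactants: 14 (2S)-4-(3,4-dimethoxyphenyl)-1-(2-pentyl-1,3-dithian-2-yl)butan-2-ol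
Product: 15 (3S)-1-(3,4-dimethoxyphenyl)-3-hydroxydecan-5-one
Conditions: MeI, CaCO3, MeCN/H2O (9:1), 40 °C
Reagents that add atoms: water, O
Why: S-Methylation by iodomethane gives a sulfonium ion that opens to a thionium ion and is hydrolysed by water (alkylative dethioketalisation), while CaCO3 takes up the HI so that the β-hydroxy ketone should neither dehydrate nor undergo retro-aldol cleavage, and the non-oxidative conditions spare the electron-rich arene.

**Step 7**
Reactants: 15 (3S)-1-(3,4-dimethoxyphenyl)-3-hydroxydecan-5-one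
Product: 16 (3S,5S)-1-(3,4-dimethoxyphenyl)-5-hydroxydecan-3-yl acetate
Conditions: MeCHO (excess, freshly distilled), SmI2 (0.3 equiv), THF, −10 °C; pH 7 buffer work-up
Reagents that add atoms: acetaldehyde, CC=O
Why: Evans–Tishchenko reduction: the trivalent samarium catalyst formed from SmI2 and acetaldehyde holds the hemiacetal at O3 and the C5 carbonyl in a chair-like six-membered transition state, so hydride passes intramolecularly to the ketone face that gives the 3,5-anti product (C5 = S, controlled by the C3 stereocentre), and the hemiacetal carbon ends as the acetate on O3.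

**Compound list**
1 | 3,4-dimethoxybenzyl chloride | COc1ccc(CCl)cc1OC | starting material
2 | (S)-epichlorohydrin | ClC[C@@H]1CO1 | starting material
3 | 3,4-dimethoxybenzylmagnesium chloride | COc1ccc(C[Mg]Cl)cc1OC | intermediate
4 | (2S)-1-chloro-4-(3,4-dimethoxyphenyl)butan-2-ol | COc1ccc(CC[C@H](O)CCl)cc1OC | intermediate
5 | (2S)-2-[2-(3,4-dimethoxyphenyl)ethyl]oxirane | COc1ccc(CC[C@H]2CO2)cc1OC | intermediate
6 | 1,3-dithiane | C1CSCSC1 | starting material
7 | 2-lithio-1,3-dithiane | [Li]C1SCCCS1 | intermediate
8 | 2-(tert-butyldimethylsilyl)-1,3-dithiane | CC(C)(C)[Si](C)(C)C1SCCCS1 | intermediate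
9 | 1-iodopentane | CCCCCI | starting material
10 | 2-lithio-2-(tert-butyldimethylsilyl)-1,3-dithiane | CC(C)(C)[Si](C)(C)C1([Li])SCCCS1 | intermediate
11 | lithium (2S)-1-[2-(tert-butyldimethylsilyl)-1,3-dithian-2-yl]-4-(3,4-dimethoxyphenyl)butan-2-olate | COc1ccc(CC[C@H](O[Li])CC2(SCCCS2)[Si](C)(C)C(C)(C)C)cc1OC | intermediate
12 | {2-[(2S)-2-(tert-butyldimethylsilyloxy)-4-(3,4-dimethoxyphenyl)butyl]-1,3-dithian-2-yl}lithium | COc1ccc(CC[C@H](O[Si](C)(C)C(C)(C)C)CC2([Li])SCCCS2)cc1OC | intermediate
13 | tert-butyl{[(2S)-4-(3,4-dimethoxyphenyl)-1-(2-pentyl-1,3-dithian-2-yl)butan-2-yl]oxy}dimethylsilane | CCCCCC1(SCCCS1)C[C@H](CCc1ccc(OC)c(OC)c1)O[Si](C)(C)C(C)(C)C | intermediate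
14 | (2S)-4-(3,4-dimethoxyphenyl)-1-(2-pentyl-1,3-dithian-2-yl)butan-2-ol | COc1ccc(CC[C@H](O)CC2(CCCCC)SCCCS2)cc1OC | intermediate
15 | (3S)-1-(3,4-dimethoxyphenyl)-3-hydroxydecan-5-one | COc1ccc(CC[C@H](O)CC(=O)CCCCC)cc1OC | intermediate
16 | (3S,5S)-1-(3,4-dimethoxyphenyl)-5-hydroxydecan-3-yl acetate | CCCCC[C@H](O)C[C@H](CCc1ccc(OC)c(OC)c1)OC(C)=O | target

**Total step count:** 7
**Longest linear sequence:** 6 steps (steps 1, 2, 4, 5, 6 and 7)

**Steps most likely to fail**

Step 4. The relay may break down if silicon migrates before the epoxide is consumed, so that the relayed anion takes up a second molecule of epoxide, or if the hindered anion is protonated before it is alkylated. The fallback makes the same two bonds in two flasks and in the opposite order. It sets out from 6, which is lithiated (n-BuLi, THF, −30 °C) and alkylated with 9 to give 2-pentyl-1,3-dithiane F1 (Corey–Seebach alkylation). F1 is lithiated again (t-BuLi, THF/HMPA, −78 °C) and should open epoxide 5 at its CH2 terminus; aqueous work-up should deliver 14 directly, where the fallback rejoins the route, so that steps 3 and 5 are not needed.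

Step 7. Hydride transfer may stall if acetaldehyde is used up by aldol or pinacol side reactions, and the acetyl group may wander from O3 to O5 during the reaction or on isolation. The fallback sets C5 by an ether-directed reduction and then exchanges protecting groups. It sets out from 14 and comes back at 16:
- Benzylation (NaH, BnBr, THF/DMF, 0 °C → rt) should give 2-[(2S)-2-(benzyloxy)-4-(3,4-dimethoxyphenyl)butyl]-2-pentyl-1,3-dithiane F2.
- Alkylative hydrolysis of the dithiane (MeI, CaCO3, aq. MeCN) should give (3S)-3-(benzyloxy)-1-(3,4-dimethoxyphenyl)decan-5-one F3.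
- Reduction with SmI2 and MeOH in THF at 0 °C, a reaction known to turn β-alkoxy ketones into anti-1,3-diol monoethers, should give (3S,5S)-3-(benzyloxy)-1-(3,4-dimethoxyphenyl)decan-5-ol F4.
- Silylation (TBSOTf, 2,6-lutidine, CH2Cl2) should give {[(3S,5S)-3-(benzyloxy)-1-(3,4-dimethoxyphenyl)decan-5-yl]oxy}(tert-butyl)dimethylsilane F5.
- Hydrogenolysis (H2, Pd/C, EtOAc) should give (3S,5S)-5-[(tert-butyldimethylsilyl)oxy]-1-(3,4-dimethoxyphenyl)decan-3-ol F6.
- Acetylation (Ac2O, pyridine, DMAP) should give (3S,5S)-5-[(tert-butyldimethylsilyl)oxy]-1-(3,4-dimethoxyphenyl)decan-3-yl acetate F7.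
- HF·pyridine in THF at 0 °C then frees O5 under mildly acidic conditions, in which acetyl migration is slow, and should give 16.

Step 1. Formation of the electron-rich benzylic Grignard reagent may be overtaken by Wurtz homocoupling, and direct displacement of chloride in 2 would erode the enantiomeric purity. The fallback uses 1 as the electrophile and takes the stereocentre from a kinetic resolution. It sets out from 1, which is coupled with allylmagnesium chloride (Li2CuCl4 cat., THF, 0 °C) to give 4-(3,4-dimethoxyphenyl)but-1-ene F8. Epoxidation with mCPBA (NaHCO3, CH2Cl2, 0 °C) should give racemic 2-[2-(3,4-dimethoxyphenyl)ethyl]oxirane F9. Hydrolytic kinetic resolution (Jacobsen) with 0.55 equiv of water and the (S,S)-(salen)Co(OAc) complex (trivalent cobalt; the antipode that hydrolyses the R epoxide) should leave the S epoxide and convert the other enantiomer into (2R)-4-(3,4-dimethoxyphenyl)butane-1,2-diol F10, which is removed by chromatography. The fallback rejoins the route at 5, so that step 2 is not needed.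

**Further compounds**
F1 | step 4 | 2-pentyl-1,3-dithiane | CCCCCC1SCCCS1
F2 | step 7 | 2-[(2S)-2-(benzyloxy)-4-(3,4-dimethoxyphenyl)butyl]-2-pentyl-1,3-dithiane | COc1ccc(CC[C@H](OCc2ccccc2)CC3(CCCCC)SCCCS3)cc1OC
F3 | step 7 | (3S)-3-(benzyloxy)-1-(3,4-dimethoxyphenyl)decan-5-one | COc1ccc(CC[C@H](OCc2ccccc2)CC(=O)CCCCC)cc1OC
F4 | step 7 | (3S,5S)-3-(benzyloxy)-1-(3,4-dimethoxyphenyl)decan-5-ol | CCCCC[C@H](O)C[C@H](CCc1ccc(OC)c(OC)c1)OCc1ccccc1
F5 | step 7 | {[(3S,5S)-3-(benzyloxy)-1-(3,4-dimethoxyphenyl)decan-5-yl]oxy}(tert-butyl)dimethylsilane | CCCCC[C@H](O[Si](C)(C)C(C)(C)C)C[C@H](CCc1ccc(OC)c(OC)c1)OCc1ccccc1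
F6 | step 7 | (3S,5S)-5-[(tert-butyldimethylsilyl)oxy]-1-(3,4-dimethoxyphenyl)decan-3-ol | CCCCC[C@H](O[Si](C)(C)C(C)(C)C)C[C@H](CCc1ccc(OC)c(OC)c1)O
F7 | step 7 | (3S,5S)-5-[(tert-butyldimethylsilyl)oxy]-1-(3,4-dimethoxyphenyl)decan-3-yl acetate | CCCCC[C@H](O[Si](C)(C)C(C)(C)C)C[C@H](CCc1ccc(OC)c(OC)c1)OC(C)=O
F8 | step 1 | 4-(3,4-dimethoxyphenyl)but-1-ene | COc1ccc(CCC=C)cc1OC
F9 | step 1 | racemic 2-[2-(3,4-dimethoxyphenyl)ethyl]oxirane | COc1ccc(CCC2CO2)cc1OC
F10 | step 1 | (2R)-4-(3,4-dimethoxyphenyl)butane-1,2-diol | COc1ccc(CC[C@@H](O)CO)cc1OC
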